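**Strategy**

The chromone is cut through ring A at C4a–C5, C5–C6 and C7–C8, so that the benzene ring is grown onto an existing 4-pyranone (ring C) that already carries the 2-aryloxy group. In one operation an alkyl(pyranonyl)ketene and tert-butoxyethyne give, by way of a cyclobutenone and a dienylketene, ring A with 5-OH, 6-H, 7-O-tert-butyl and 8-prenyl in place. The step exploits the resorcinol pattern of ring A and the enol-ether C=C of ring C (future C8a=C4a), whose CH carbon becomes C4a. The precursor is the α-prenylated (4-oxopyran-2-yl)acetyl chloride 10, made from a 6-methylpyranone by two lateral metalations.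

Key step: step 8

Remarks on the chemistry:
- In the 4-oxo-4H-pyran-2-yl unit of 10, the ring carbon that closes ring A is C3, the CH next to the side-chain-bearing C2. The double bond used is C2=C3, not the aryloxy-bearing C5=C6.
- tert-Butoxyethyne is assumed to be purchased. It is kept below 30 °C until consumed or removed, because it loses isobutene on warming.
- Compounds 9, 10, 13 and 15 are racemic. The target has no stereocentre.

**Route**

Step 1
Reactants: 1 4,4-bis(methylsulfanyl)but-3-en-2-one
Product: 2 1,1-bis(methylsulfanyl)hex-1-ene-3,5-dione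
Conditions: 1 (2 equiv), LiN(SiMe3)2 (2.1 equiv), toluene–THF, 0 °C; AcCl (1 equiv), 0 °C; aq. NH4Cl
Reagents that add atoms: acetyl chloride, CC(Cl)=O
Why: Claisen-type C-acylation of the kinetic lithium enolate of the methyl ketone with an acid chloride, in which the second equivalent of enolate takes up the acidic proton of the β-diketone and is recovered as 1.

Step 2
Reactants: 2 1,1-bis(methylsulfanyl)hex-1-ene-3,5-dione
Product: 3 6-methyl-2-(methylsulfanyl)-4H-pyran-4-one
Conditions: p-TsOH·H2O (10 mol%), toluene, 80 °C, N2 sweep into a bleach scrubber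
Reagents that add atoms: none
Why: Acid-catalysed cyclocondensation of a 1,3,5-tricarbonyl equivalent to a 4-pyranone, in which the enol oxygen of the 5-keto group adds 6-endo to the ketene dithioacetal carbon (oxa-Michael addition–elimination) and methanethiol is lost.

Step 3
Reactants: 3 6-methyl-2-(methylsulfanyl)-4H-pyran-4-one
Product: 4 2-(methanesulfonyl)-6-methyl-4H-pyran-4-one
Conditions: mCPBA (2.3 equiv), CH2Cl2, 0 °C to rt; cold aq. NaHCO3 wash, used without chromatography
Reagents that add atoms: mCPBA (3-chloroperoxybenzoic acid), O=C(OO)c1cccc(Cl)c1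
Why: Peracid oxidation of the sulfide to the sulfone, which the electron-poor ring double bonds of the pyranone should survive without epoxidation.

Step 4
Reactants: 4 2-(methanesulfonyl)-6-methyl-4H-pyran-4-one; 5 4-methoxyphenol
Product: 6 2-(4-methoxyphenoxy)-6-methyl-4H-pyran-4-one
Conditions: K2CO3, MeCN, 0 °C to rt
Reagents that add atoms: none
Why: Addition–elimination (vinylogous acyl substitution) of the phenoxide at the sulfonyl-bearing C2, the reaction type by which phenoxides displace sulfinate from 2-sulfonylchromones; C2 is the most electrophilic ring carbon and methanesulfinate the only good leaving group.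

Step 5
Reactants: 6 2-(4-methoxyphenoxy)-6-methyl-4H-pyran-4-one; 7 prenyl bromide (1-bromo-3-methylbut-2-ene)
Product: 8 2-(4-methoxyphenoxy)-6-(4-methylpent-3-en-1-yl)-4H-pyran-4-one
Conditions: LiN(SiMe3)2 (1.05 equiv), THF, −78 °C (6 added to the base); 7 (1.2 equiv), −78 to −30 °C; aq. NH4Cl
Reagents that add atoms: none
Why: Lateral (vinylogous) deprotonation of the 6-methyl group gives the extended lithium enolate, which should be C-alkylated at the exocyclic carbon by SN2 reaction with the primary allylic bromide, while the non-nucleophilic amide base and inverse addition spare C2 and its aryloxy group.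

Step 6
Reactants: 8 2-(4-methoxyphenoxy)-6-(4-methylpent-3-en-1-yl)-4H-pyran-4-one
Product: 9 2-[6-(4-methoxyphenoxy)-4-oxo-4H-pyran-2-yl]-5-methylhex-4-enoic acid (racemic)
Conditions: LiN(SiMe3)2 (1.1 equiv), THF, −78 °C; dry CO2, −78 °C; 1 M HCl to pH 3 at 0 °C, extracted cold and used at once
Reagents that add atoms: carbon dioxide, O=C=O
Why: Carboxylation of the lithiated lateral methylene gives the acid directly, so that no ester must be hydrolysed beside the hydroxide-labile 2-aryloxy group; the new stereocentre forms as a racemate and is erased in step 8.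

Step 7
Reactants: 9 2-[6-(4-methoxyphenoxy)-4-oxo-4H-pyran-2-yl]-5-methylhex-4-enoic acid (racemic)
Product: 10 2-[6-(4-methoxyphenoxy)-4-oxo-4H-pyran-2-yl]-5-methylhex-4-enoyl chloride (racemic)
Conditions: 1-chloro-N,N,2-trimethylprop-1-en-1-amine (1.1 equiv), CH2Cl2, 0 °C to rt; concentrated below 25 °C, used crude
Reagents that add atoms: 1-chloro-N,N,2-trimethylprop-1-en-1-amine (Ghosez reagent), CC(C)=C(Cl)N(C)C
Why: The α-chloroenamine converts the acid into the acid chloride under neutral conditions through an acyloxyiminium chloride and releases only an amide, so that neither HCl nor heat reaches the prenyl alkene or the decarboxylation-prone pyranylacetic acid.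

Step 8
Reactants: 10 2-[6-(4-methoxyphenoxy)-4-oxo-4H-pyran-2-yl]-5-methylhex-4-enoyl chloride (racemic); 11 tert-butoxyethyne
Product: 16 7-tert-butoxy-5-hydroxy-2-(4-methoxyphenoxy)-8-(3-methylbut-2-en-1-yl)-4H-chromen-4-one, via ketene 12 (not isolated), via cyclobutenone 13 (not isolated), via dienylketene 14 (not isolated), via dienone 15 (not isolated)
Conditions: 11 (2.5 equiv), Et3N (1.2 equiv, added slowly), toluene, 0 to 25 °C; filtered, excess 11 evaporated below 30 °C; toluene, 80 °C
Reagents that add atoms: none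
Why: Proposed new method: Et3N dehydrochlorinates 10 to ketene 12, whose carbonyl carbon is attacked by the unsubstituted, nucleophilic carbon of the alkynyl ether, so that the (2+2) cycloadduct is the 3-tert-butoxycyclobutenone 13 with C5–C6 and C7–C8 already formed. On heating, 13 should open reversibly (four-electron electrocyclic opening) to dienylketene 14, and ring A then closes by thermal six-electron disrotatory electrocyclization of the ketene carbon onto pyranone C3, giving dienone 15, which enolizes to phenol 16 because its C4a–H lies between two carbonyl groups. The closest known reaction type is the Danheiser benzannulation of vinylketenes and arylketenes with alkoxy- or siloxyalkynes, including the classical arylketene–ethoxyethyne route to 3-alkoxy-1-naphthols; a 4-pyranone C=C as the third π component has not been shown, but C3 is the nucleophilic enol-ether carbon of the pyranone and matches the electrophilic ketene carbon. No stereocentre has to be controlled, since the quaternary carbon of 13 and C4a of 15 are racemic and are erased by ring opening and enolization. The step needs the right cycloaddition regiochemistry, which the polarization of the alkynyl ether fixes, and closure at the pyranone only, which is secured because the geometric isomer of 14 with prenyl cis to the ketene can merely revert to 13 and because the other neighbour of the attachment carbon is the ring oxygen, leaving C3 as the sole terminus. The two-temperature protocol keeps the thermally labile alkyne and the free ketene away from the hot stage and from the phenol that forms there.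

Step 9
Reactants: 16 7-tert-butoxy-5-hydroxy-2-(4-methoxyphenoxy)-8-(3-methylbut-2-en-1-yl)-4H-chromen-4-one
Product: 17 5,7-dihydroxy-2-(4-methoxyphenoxy)-8-(3-methylbut-2-en-1-yl)-4H-chromen-4-one
Conditions: TFA–CH2Cl2 (1:4), 0 °C, short contact under N2 sweep; poured into cold aq. NaHCO3
Reagents that add atoms: none
Why: Acidolysis of the aryl tert-butyl ether (E1 loss of the tert-butyl cation as isobutene) should be easy because O7 is a vinylogous ester oxygen para to C4a, so that dilute cold acid and a short contact time should suffice and leave the prenyl alkene beside the new 7-OH unprotonated.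

**Compound list**

1 | 4,4-bis(methylsulfanyl)but-3-en-2-one | CSC(SC)=CC(C)=O | starting material
2 | 1,1-bis(methylsulfanyl)hex-1-ene-3,5-dione | CSC(SC)=CC(=O)CC(C)=O | intermediate
3 | 6-methyl-2-(methylsulfanyl)-4H-pyran-4-one | CSc1cc(=O)cc(C)o1 | intermediate
4 | 2-(methanesulfonyl)-6-methyl-4H-pyran-4-one | CS(=O)(=O)c1cc(=O)cc(C)o1 | intermediate
5 | 4-methoxyphenol | COc1ccc(O)cc1 | starting material
6 | 2-(4-methoxyphenoxy)-6-methyl-4H-pyran-4-one | COc1ccc(Oc2cc(=O)cc(C)o2)cc1 | intermediate
7 | prenyl bromide (1-bromo-3-methylbut-2-ene) | CC(C)=CCBr | starting material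
8 | 2-(4-methoxyphenoxy)-6-(4-methylpent-3-en-1-yl)-4H-pyran-4-one | COc1ccc(Oc2cc(=O)cc(CCC=C(C)C)o2)cc1 | intermediate
9 | 2-[6-(4-methoxyphenoxy)-4-oxo-4H-pyran-2-yl]-5-methylhex-4-enoic acid (racemic) | COc1ccc(Oc2cc(=O)cc(C(CC=C(C)C)C(=O)O)o2)cc1 | intermediate
10 | 2-[6-(4-methoxyphenoxy)-4-oxo-4H-pyran-2-yl]-5-methylhex-4-enoyl chloride (racemic) | COc1ccc(Oc2cc(=O)cc(C(CC=C(C)C)C(Cl)=O)o2)cc1 | intermediate
11 | tert-butoxyethyne | C#COC(C)(C)C | starting material
12 | 2-[6-(4-methoxyphenoxy)-4-oxo-4H-pyran-2-yl]-5-methylhexa-1,4-dien-1-one (ketene, not isolated) | COc1ccc(Oc2cc(=O)cc(C(CC=C(C)C)=C=O)o2)cc1 | intermediate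
13 | 3-tert-butoxy-4-[6-(4-methoxyphenoxy)-4-oxo-4H-pyran-2-yl]-4-(3-methylbut-2-en-1-yl)cyclobut-2-en-1-one (racemic, not isolated) | COc1ccc(Oc2cc(=O)cc(C3(CC=C(C)C)C(=O)C=C3OC(C)(C)C)o2)cc1 | intermediate
14 | (3E)-3-tert-butoxy-4-[6-(4-methoxyphenoxy)-4-oxo-4H-pyran-2-yl]-7-methylocta-1,3,6-trien-1-one (dienylketene, productive isomer, not isolated) | O=C=C/C(OC(C)(C)C)=C(/CC=C(C)C)c1cc(=O)cc(Oc2ccc(OC)cc2)o1 | intermediate
15 | 7-tert-butoxy-2-(4-methoxyphenoxy)-8-(3-methylbut-2-en-1-yl)-4aH-chromene-4,5-dione (racemic, not isolated) | COc1ccc(OC2=CC(=O)C3C(=O)C=C(OC(C)(C)C)C(CC=C(C)C)=C3O2)cc1 | intermediate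
16 | 7-tert-butoxy-5-hydroxy-2-(4-methoxyphenoxy)-8-(3-methylbut-2-en-1-yl)-4H-chromen-4-one | CC(C)(C)Oc1cc(O)c2c(c1CC=C(C)C)oc(Oc1ccc(OC)cc1)cc2=O | intermediate
17 | 5,7-dihydroxy-2-(4-methoxyphenoxy)-8-(3-methylbut-2-en-1-yl)-4H-chromen-4-one | COc1ccc(Oc2cc(=O)c3c(O)cc(O)c(CC=C(C)C)c3o2)cc1 | target

**Step count and risks**

Total step count: 9. Longest linear sequence: 9 steps (1 to 17).

Steps most likely to fail:

1. Step 8. The ketene may dimerize or be consumed before it meets the alkynyl ether, or the dienylketene may not close onto the pyranone and may be lost by other pathways. The fallback uses known chromone chemistry, in which ring C is built on a preformed ring A and the prenyl group is placed last. It sets out from 4-methoxyphenol 5 and comes back to the route at the target 17.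
   - Purchased 1-[2,4-bis(benzyloxy)-6-hydroxyphenyl]ethan-1-one F1 would be condensed with CS2 (KOC(CH3)3, THF) to 5,7-bis(benzyloxy)-4-hydroxy-2H-chromene-2-thione F2.
   - S-Methylation (MeI, K2CO3, acetone) would give 5,7-bis(benzyloxy)-2-(methylsulfanyl)-4H-chromen-4-one F3.
   - mCPBA would give 5,7-bis(benzyloxy)-2-(methanesulfonyl)-4H-chromen-4-one F4, from which 5 with K2CO3 would displace sulfinate to give 5,7-bis(benzyloxy)-2-(4-methoxyphenoxy)-4H-chromen-4-one F5.
   - Hydrogenolysis (H2, Pd/C, EtOAc) would give 5,7-dihydroxy-2-(4-methoxyphenoxy)-4H-chromen-4-one F6.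
   - Selective acetylation of the unchelated 7-OH (Ac2O, pyridine, 0 °C) would give 5-hydroxy-2-(4-methoxyphenoxy)-4-oxo-4H-chromen-7-yl acetate F7.
   - Mitsunobu etherification of the 5-OH with 3-methylbut-2-en-1-ol (PPh3, DIAD, THF) would give 2-(4-methoxyphenoxy)-5-[(3-methylbut-2-en-1-yl)oxy]-4-oxo-4H-chromen-7-yl acetate F8.
   - A Claisen–Cope rearrangement catalysed by Eu(fod)3 (fod = 6,6,7,7,8,8,8-heptafluoro-2,2-dimethyloctane-3,5-dionate; CHCl3, 60 °C) would move the prenyl group from O5 through C6 to C8 and give 5-hydroxy-2-(4-methoxyphenoxy)-8-(3-methylbut-2-en-1-yl)-4-oxo-4H-chromen-7-yl acetate F9.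
   - Mild deacetylation (NH4OAc, aqueous MeOH, rt) would then give 17.

2. Step 6. Metalation at the secondary lateral carbon of 8 may be slow or stray to a ring position, the dienolate may attack C2 of unreacted pyranone with loss of aryloxide, and the acid may lose CO2 if it is warmed. The fallback reverses the order of the two C–C bond formations, so that the harder bond is made from a doubly stabilized anion. It sets out from 6 and comes back at 9, bypassing 8. Lateral lithiation of 6 (LiN(SiMe3)2, THF, −78 °C) and CO2 would give 2-[6-(4-methoxyphenoxy)-4-oxo-4H-pyran-2-yl]acetic acid F10. Its dianion (LiN(SiMe3)2, 2.1 equiv, −78 °C) would be alkylated with prenyl bromide 7 at the carbon flanked by carboxylate and pyranone.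

3. Step 9. The prenyl alkene may be protonated next to the freed 7-OH and close to a dimethylchroman ring, or the tert-butyl cation may alkylate C6. The fallback exchanges the protecting group without Brønsted acid. It sets out from 16 and comes back at 17. Me3SiOTf and 2,6-lutidine (CH2Cl2, 0 °C) would replace the tert-butyl group by silicon, the cation leaving as isobutene under buffering, and would silylate the 5-OH, giving 2-(4-methoxyphenoxy)-8-(3-methylbut-2-en-1-yl)-5,7-bis[(trimethylsilyl)oxy]-4H-chromen-4-one F11. Methanolysis of the two aryl silyl ethers (MeOH, catalytic KF, 0 °C) would give 17.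

**Further compounds**

F1 | step 8 | 1-[2,4-bis(benzyloxy)-6-hydroxyphenyl]ethan-1-one (purchased) | CC(=O)c1c(O)cc(OCc2ccccc2)cc1OCc1ccccc1
F2 | step 8 | 5,7-bis(benzyloxy)-4-hydroxy-2H-chromene-2-thione | Oc1cc(=S)oc2cc(OCc3ccccc3)cc(OCc3ccccc3)c12
F3 | step 8 | 5,7-bis(benzyloxy)-2-(methylsulfanyl)-4H-chromen-4-one | CSc1cc(=O)c2c(OCc3ccccc3)cc(OCc3ccccc3)cc2o1
F4 | step 8 | 5,7-bis(benzyloxy)-2-(methanesulfonyl)-4H-chromen-4-one | CS(=O)(=O)c1cc(=O)c2c(OCc3ccccc3)cc(OCc3ccccc3)cc2o1
F5 | step 8 | 5,7-bis(benzyloxy)-2-(4-methoxyphenoxy)-4H-chromen-4-one | COc1ccc(Oc2cc(=O)c3c(OCc4ccccc4)cc(OCc4ccccc4)cc3o2)cc1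
F6 | step 8 | 5,7-dihydroxy-2-(4-methoxyphenoxy)-4H-chromen-4-one | COc1ccc(Oc2cc(=O)c3c(O)cc(O)cc3o2)cc1
F7 | step 8 | 5-hydroxy-2-(4-methoxyphenoxy)-4-oxo-4H-chromen-7-yl acetate | COc1ccc(Oc2cc(=O)c3c(O)cc(OC(C)=O)cc3o2)cc1
F8 | step 8 | 2-(4-methoxyphenoxy)-5-[(3-methylbut-2-en-1-yl)oxy]-4-oxo-4H-chromen-7-yl acetate | COc1ccc(Oc2cc(=O)c3c(OCC=C(C)C)cc(OC(C)=O)cc3o2)cc1
F9 | step 8 | 5-hydroxy-2-(4-methoxyphenoxy)-8-(3-methylbut-2-en-1-yl)-4-oxo-4H-chromen-7-yl acetate | COc1ccc(Oc2cc(=O)c3c(O)cc(OC(C)=O)c(CC=C(C)C)c3o2)cc1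
F10 | step 6 | 2-[6-(4-methoxyphenoxy)-4-oxo-4H-pyran-2-yl]acetic acid | COc1ccc(Oc2cc(=O)cc(CC(=O)O)o2)cc1
F11 | step 9 | 2-(4-methoxyphenoxy)-8-(3-methylbut-2-en-1-yl)-5,7-bis[(trimethylsilyl)oxy]-4H-chromen-4-one | COc1ccc(Oc2cc(=O)c3c(O[Si](C)(C)C)cc(O[Si](C)(C)C)c(CC=C(C)C)c3o2)cc1
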